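**Retrosynthetic overview**

1. Target 21 comes from methyl ester 20 by hydrolysis; 20 comes from silylalkyne 19 by desilylative bromination.
2. The route is built around an allylic C–O bond: alcohol 17 is esterified to picolinate 18, and this C–O bond is then exchanged, with 1,3-chirality transfer, for the C–CH3 bond of the methyl stereocentre, giving the (E,E)-diene of 19 in the same step.
3. Alcohol 17 comes from diyne 9 (carboalumination) and enal 15 by enantioselective alkenyl addition.
4. Enal 15 comes from allylic alcohol 12 by Charette cyclopropanation (the only ring, formed before fragment union), then oxidation/Wittig; 12 comes from cross-metathesis of 10 and 11.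
5. Diyne 9 comes from chiral-pool bromo alcohol 1 by triflate alkynylation and a copper-catalysed Grignard coupling.

Assumption: the target SMILES corresponds to 4-[(1R,2R)-2-[(2S,3E,5E,10R)-13-bromo-6,10-dimethyltrideca-3,5-dien-12-yn-2-yl]cyclopropyl]butanoic acid, and compounds 1, 2, 6, 10 and 11 are bought.

**Route**

Step 1
Reactants: 1 (2S)-3-bromo-2-methylpropan-1-ol; 2 ethynyltri(propan-2-yl)silane
Product: 5 [(4S)-5-bromo-4-methylpent-1-yn-1-yl]tri(propan-2-yl)silane, via lithium silylacetylide 3 (not isolated), via triflate 4 (not isolated)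
Conditions: 2, n-BuLi, THF, −78 °C; separately 1, n-BuLi, Et2O, −78 °C, then Tf2O; acetylide solution and DMPU added, −78 to 0 °C
Reagents that add atoms: none
Why: SN2 alkylation of a lithium acetylide by a primary triflate made in situ, which reacts far faster than the primary bromide; the chiral-pool stereocentre is not involved.

Step 2
Reactants: 5 [(4S)-5-bromo-4-methylpent-1-yn-1-yl]tri(propan-2-yl)silane; 6 (4-bromobut-1-yn-1-yl)trimethylsilane
Product: 8 trimethyl[(6R)-6-methyl-9-[tri(propan-2-yl)silyl]nona-1,8-diyn-1-yl]silane, via butynylmagnesium bromide 7 (not isolated)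
Conditions: 6, Mg, THF, 40 °C; then 5, Li2CuCl4 (3 mol%), NMP, THF, 0 °C to rt
Reagents that add atoms: none
Why: Copper-catalysed Kumada-type sp3–sp3 cross-coupling of a primary alkyl bromide with a primary Grignard reagent; the stereocentre is untouched (the descriptor changes to R only through priorities).

Step 3
Reactants: 8 trimethyl[(6R)-6-methyl-9-[tri(propan-2-yl)silyl]nona-1,8-diyn-1-yl]silane
Product: 9 [(4R)-4-methylnona-1,8-diyn-1-yl]tri(propan-2-yl)silane
Conditions: K2CO3 (0.2 equiv), MeOH, rt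
Reagents that add atoms: none
Why: Methoxide-mediated protiodesilylation removes the unhindered trimethylsilyl group while the bulky tri(propan-2-yl)silyl alkyne survives.

Step 4
Reactants: 10 methyl hex-5-enoate; 11 (2Z)-but-2-ene-1,4-diol
Product: 12 methyl (5E)-7-hydroxyhept-5-enoate
Conditions: second-generation Hoveyda–Grubbs catalyst (2 mol%), 11 (3 equiv), CH2Cl2, 40 °C
Reagents that add atoms: none
Why: Olefin cross-metathesis of a terminal alkene with an excess of a symmetrical allylic diol gives the E-allylic alcohol (about 10:1 E/Z expected; minor isomer removed by chromatography).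

Step 5
Reactants: 12 methyl (5E)-7-hydroxyhept-5-enoate
Product: 13 methyl 4-[(1R,2R)-2-(hydroxymethyl)cyclopropyl]butanoate
Conditions: Et2Zn, CH2I2, DME, CH2Cl2, −10 °C; then 12 and (4S,5S)-2-butyl-N,N,N′,N′-tetramethyl-1,3,2-dioxaborolane-4,5-dicarboxamide (1.2 equiv), 0 °C to rt; aq NH4Cl, then aq NaOH
Reagents that add atoms: diiodomethane, ICI
Why: Charette asymmetric Simmons–Smith cyclopropanation; the zinc alkoxide bound to the (S,S)-dioxaborolane directs stereospecific CH2 transfer to one face of the E-alkene and sets both ring stereocentres (1R,2R, trans).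

Step 6
Reactants: 13 methyl 4-[(1R,2R)-2-(hydroxymethyl)cyclopropyl]butanoate
Product: 15 methyl 4-[(1R,2R)-2-[(1E)-3-oxoprop-1-en-1-yl]cyclopropyl]butanoate, via cyclopropanecarbaldehyde 14 (not isolated)
Conditions: TEMPO (10 mol%), PhI(OAc)2 (1.1 equiv), CH2Cl2, rt; then Ph3P=CHCHO (1.2 equiv), 40 °C
Reagents that add atoms: (triphenyl-λ5-phosphanylidene)acetaldehyde, O=CC=P(c1ccccc1)(c1ccccc1)c1ccccc1
Why: Nitroxyl-catalysed alcohol oxidation followed by Wittig olefination with the stabilised formyl ylide gives the E-enal; the trans ring configuration is the thermodynamic one and is kept.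

Step 7
Reactants: 9 [(4R)-4-methylnona-1,8-diyn-1-yl]tri(propan-2-yl)silane; 15 methyl 4-[(1R,2R)-2-[(1E)-3-oxoprop-1-en-1-yl]cyclopropyl]butanoate
Product: 17 methyl 4-[(1R,2R)-2-[(1E,3S,4E,9R)-3-hydroxy-5,9-dimethyl-12-[tri(propan-2-yl)silyl]dodeca-1,4-dien-11-yn-1-yl]cyclopropyl]butanoate, via alkenylalane 16 (not isolated)
Conditions: 9 (1.3 equiv), Me3Al (2 equiv), (C5H5)2ZrCl2 (0.2 equiv), CH2Cl2, 0 °C to rt; then Ti(OiPr)4 (3 equiv), (R)-3-(3,5-diphenylphenyl)-H8-BINOL (5 mol%), 15, THF, 0 °C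
Reagents that add atoms: trimethylaluminium, C[Al](C)C
Why: Negishi zirconium-catalysed syn-carboalumination gives the (E)-2-methylalkenylalane (the silylalkyne is inert), and titanium/H8-BINOL-catalysed enantioselective 1,2-alkenyl transfer to the enal (Re face expected with the R ligand) sets the 3S carbinol with retention of alkene geometry.

Step 8
Reactants: 17 methyl 4-[(1R,2R)-2-[(1E,3S,4E,9R)-3-hydroxy-5,9-dimethyl-12-[tri(propan-2-yl)silyl]dodeca-1,4-dien-11-yn-1-yl]cyclopropyl]butanoate
Product: 18 (1E,3S,4E,9R)-1-[(1R,2R)-2-(4-methoxy-4-oxobutyl)cyclopropyl]-5,9-dimethyl-12-[tri(propan-2-yl)silyl]dodeca-1,4-dien-11-yn-3-yl pyridine-2-carboxylate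
Conditions: pyridine-2-carboxylic acid (1.5 equiv), DCC (1.5 equiv), DMAP (0.1 equiv), CH2Cl2, 0 °C; used at once
Reagents that add atoms: pyridine-2-carboxylic acid, OC(=O)c1ccccn1
Why: Steglich esterification under non-ionising conditions forms the allylic C–O ester with retention and installs the chelating leaving group.

Step 9
Reactants: 18 (1E,3S,4E,9R)-1-[(1R,2R)-2-(4-methoxy-4-oxobutyl)cyclopropyl]-5,9-dimethyl-12-[tri(propan-2-yl)silyl]dodeca-1,4-dien-11-yn-3-yl pyridine-2-carboxylate
Product: 19 methyl 4-[(1R,2R)-2-[(2S,3E,5E,10R)-6,10-dimethyl-13-[tri(propan-2-yl)silyl]trideca-3,5-dien-12-yn-2-yl]cyclopropyl]butanoate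
Conditions: MeMgBr (2.0 equiv), CuBr·SMe2 (1.0 equiv), THF, −78 to −40 °C
Reagents that add atoms: methylmagnesium bromide, C[Mg]Br
Why: Proposed new method: copper-mediated anti-SN2′ methyl transfer to a doubly allylic (1,4-dien-3-yl) picolinate, a substrate class on which this reactivity has not been shown; the picolinate N,O-chelates magnesium and activates the C–O bond, the methylcuprate adds anti to it at the γ-carbon of the less hindered 1,2-disubstituted alkene (the other γ-terminus is trisubstituted and would give a quaternary centre, and attack at the chosen terminus develops diene conjugation), and reductive elimination from the σ-allyl trivalent-copper intermediate forms the C–CH3 bond, so the 3S C–O stereocentre of 18 is relayed to the 2S centre of 19 through the conformer with the carbinol hydrogen eclipsing the alkene, which also fixes the new 3E alkene; the closest known reaction is the anti-SN2′ substitution of simple secondary allylic picolinates by Grignard reagents and copper salts.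

Step 10
Reactants: 19 methyl 4-[(1R,2R)-2-[(2S,3E,5E,10R)-6,10-dimethyl-13-[tri(propan-2-yl)silyl]trideca-3,5-dien-12-yn-2-yl]cyclopropyl]butanoate
Product: 20 methyl 4-[(1R,2R)-2-[(2S,3E,5E,10R)-13-bromo-6,10-dimethyltrideca-3,5-dien-12-yn-2-yl]cyclopropyl]butanoate
Conditions: NBS (1.2 equiv), AgF (1.2 equiv), MeCN, rt, dark
Reagents that add atoms: N-bromosuccinimide, O=C1CCC(=O)N1Br
Why: Silver-mediated desilylative bromination: fluoride-assisted formation of the silver acetylide and its bromination by NBS converts the silylalkyne directly into the bromoalkyne, which should outpace attack of NBS on the diene.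

Step 11
Reactants: 20 methyl 4-[(1R,2R)-2-[(2S,3E,5E,10R)-13-bromo-6,10-dimethyltrideca-3,5-dien-12-yn-2-yl]cyclopropyl]butanoate
Product: 21 4-[(1R,2R)-2-[(2S,3E,5E,10R)-13-bromo-6,10-dimethyltrideca-3,5-dien-12-yn-2-yl]cyclopropyl]butanoic acid
Conditions: LiOH (3 equiv), THF/MeOH/H2O, 0 °C to rt; then 1 M HCl, 0 °C
Reagents that add atoms: lithium hydroxide, [Li+].[OH-]
Why: Saponification of the methyl ester at low temperature; the bromoalkyne, the diene and all four stereocentres are expected to be inert to aqueous LiOH.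

**Compound list**

1 | (2S)-3-bromo-2-methylpropan-1-ol | OC[C@H](C)CBr | starting material
2 | ethynyltri(propan-2-yl)silane | C#C[Si](C(C)C)(C(C)C)C(C)C | starting material
3 | lithium [tri(propan-2-yl)silyl]acetylide | [Li]C#C[Si](C(C)C)(C(C)C)C(C)C | intermediate
4 | (2S)-3-bromo-2-methylpropyl trifluoromethanesulfonate | FC(F)(F)S(=O)(=O)OC[C@H](C)CBr | intermediate
5 | [(4S)-5-bromo-4-methylpent-1-yn-1-yl]tri(propan-2-yl)silane | CC(C)[Si](C(C)C)(C(C)C)C#CC[C@H](C)CBr | intermediate
6 | (4-bromobut-1-yn-1-yl)trimethylsilane | C[Si](C)(C)C#CCCBr | starting material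
7 | [4-(trimethylsilyl)but-3-yn-1-yl]magnesium bromide | C[Si](C)(C)C#CCC[Mg]Br | intermediate
8 | trimethyl[(6R)-6-methyl-9-[tri(propan-2-yl)silyl]nona-1,8-diyn-1-yl]silane | C[Si](C)(C)C#CCCC[C@@H](C)CC#C[Si](C(C)C)(C(C)C)C(C)C | intermediate
9 | [(4R)-4-methylnona-1,8-diyn-1-yl]tri(propan-2-yl)silane | C#CCCC[C@@H](C)CC#C[Si](C(C)C)(C(C)C)C(C)C | intermediate
10 | methyl hex-5-enoate | COC(=O)CCCC=C | starting material
11 | (2Z)-but-2-ene-1,4-diol | OC/C=C\CO | starting material
12 | methyl (5E)-7-hydroxyhept-5-enoate | COC(=O)CCC/C=C/CO | intermediate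
13 | methyl 4-[(1R,2R)-2-(hydroxymethyl)cyclopropyl]butanoate | COC(=O)CCC[C@@H]1C[C@H]1CO | intermediate
14 | methyl 4-[(1R,2R)-2-formylcyclopropyl]butanoate | COC(=O)CCC[C@@H]1C[C@H]1C=O | intermediate
15 | methyl 4-[(1R,2R)-2-[(1E)-3-oxoprop-1-en-1-yl]cyclopropyl]butanoate | COC(=O)CCC[C@@H]1C[C@H]1/C=C/C=O | intermediate
16 | dimethyl[(1E,6R)-2,6-dimethyl-9-[tri(propan-2-yl)silyl]non-1-en-8-yn-1-yl]alumane | C[Al](C)/C=C(\C)CCC[C@@H](C)CC#C[Si](C(C)C)(C(C)C)C(C)C | intermediate
17 | methyl 4-[(1R,2R)-2-[(1E,3S,4E,9R)-3-hydroxy-5,9-dimethyl-12-[tri(propan-2-yl)silyl]dodeca-1,4-dien-11-yn-1-yl]cyclopropyl]butanoate | COC(=O)CCC[C@@H]1C[C@H]1/C=C/[C@H](O)/C=C(\C)CCC[C@@H](C)CC#C[Si](C(C)C)(C(C)C)C(C)C | intermediate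
18 | (1E,3S,4E,9R)-1-[(1R,2R)-2-(4-methoxy-4-oxobutyl)cyclopropyl]-5,9-dimethyl-12-[tri(propan-2-yl)silyl]dodeca-1,4-dien-11-yn-3-yl pyridine-2-carboxylate | COC(=O)CCC[C@@H]1C[C@H]1/C=C/[C@H](OC(=O)c1ccccn1)/C=C(\C)CCC[C@@H](C)CC#C[Si](C(C)C)(C(C)C)C(C)C | intermediate
19 | methyl 4-[(1R,2R)-2-[(2S,3E,5E,10R)-6,10-dimethyl-13-[tri(propan-2-yl)silyl]trideca-3,5-dien-12-yn-2-yl]cyclopropyl]butanoate | COC(=O)CCC[C@@H]1C[C@H]1[C@@H](C)/C=C/C=C(\C)CCC[C@@H](C)CC#C[Si](C(C)C)(C(C)C)C(C)C | intermediate
20 | methyl 4-[(1R,2R)-2-[(2S,3E,5E,10R)-13-bromo-6,10-dimethyltrideca-3,5-dien-12-yn-2-yl]cyclopropyl]butanoate | COC(=O)CCC[C@@H]1C[C@H]1[C@@H](C)/C=C/C=C(\C)CCC[C@@H](C)CC#CBr | intermediate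
21 | 4-[(1R,2R)-2-[(2S,3E,5E,10R)-13-bromo-6,10-dimethyltrideca-3,5-dien-12-yn-2-yl]cyclopropyl]butanoic acid | C/C(=C\C=C\[C@H](C)[C@@H]1C[C@H]1CCCC(=O)O)CCC[C@@H](C)CC#CBr | target

**Step count and risks**

Total steps: 11. Longest linear sequence: 8 (steps 1, 2, 3, 7, 8, 9, 10, 11; the branch 4, 5, 6, 7–11 is equally long).

Step 9 (the proposed new step). It can fail by direct α-substitution, by attack at the trisubstituted allyl arm, or by prior 1,3-shift of the labile doubly allylic ester. The fallback uses known chemistry, sets out from enal 15 (with diyne 9) and rejoins at 19. Luche reduction of 15 (NaBH4, CeCl3, MeOH) gives allylic alcohol F2, and CBr4/PPh3 gives allylic bromide F3. Copper-catalysed asymmetric allylic methylation (MeMgBr, CuBr·SMe2, the Taniaphos enantiomer that gives 2S, CH2Cl2, −78 °C) gives the branched terminal alkene F4 under catalyst control. Cross-metathesis with 4,4,5,5-tetramethyl-2-vinyl-1,3,2-dioxaborolane (second-generation Grubbs catalyst) gives the (E)-alkenylboronate F5. Suzuki–Miyaura coupling (Pd(PPh3)4, aq K3PO4, THF) with vinyl iodide F1, made from 9 as in the next fallback, gives 19.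

Step 7. Methyl instead of alkenyl transfer, or low facial selectivity on this enal, would erode the relay stereocentre. The fallback sets out from 9 and 15 and rejoins at 17. Alkenylalane 16 is made as before and quenched with I2 to give vinyl iodide F1, which is coupled with 15 in a catalytic asymmetric Nozaki–Hiyama–Kishi reaction (CrCl2 and NiCl2 catalytic, Mn, chiral sulfonamide ligand, MeCN) to give 17.

Step 10. NBS may attack the electron-rich diene before Si-to-Br exchange is complete. The fallback sets out from 19 and rejoins at 20. TBAF (THF, 0 °C) gives terminal alkyne F6, which is brominated without metal by NBS/DBU (MeCN, 0 °C) through the amidinium acetylide to give 20.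

**Further compounds**

F1 | step 7 | [(4R,8E)-9-iodo-4,8-dimethylnon-8-en-1-yn-1-yl]tri(propan-2-yl)silane | I/C=C(\C)CCC[C@@H](C)CC#C[Si](C(C)C)(C(C)C)C(C)C
F2 | step 9 | methyl 4-[(1R,2R)-2-[(1E)-3-hydroxyprop-1-en-1-yl]cyclopropyl]butanoate | COC(=O)CCC[C@@H]1C[C@H]1/C=C/CO
F3 | step 9 | methyl 4-[(1R,2R)-2-[(1E)-3-bromoprop-1-en-1-yl]cyclopropyl]butanoate | COC(=O)CCC[C@@H]1C[C@H]1/C=C/CBr
F4 | step 9 | methyl 4-[(1R,2R)-2-[(2S)-but-3-en-2-yl]cyclopropyl]butanoate | COC(=O)CCC[C@@H]1C[C@H]1[C@@H](C)C=C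
F5 | step 9 | methyl 4-[(1R,2R)-2-[(2S,3E)-4-(4,4,5,5-tetramethyl-1,3,2-dioxaborolan-2-yl)but-3-en-2-yl]cyclopropyl]butanoate | COC(=O)CCC[C@@H]1C[C@H]1[C@@H](C)/C=C/B1OC(C)(C)C(C)(C)O1
F6 | step 10 | methyl 4-[(1R,2R)-2-[(2S,3E,5E,10R)-6,10-dimethyltrideca-3,5-dien-12-yn-2-yl]cyclopropyl]butanoate | COC(=O)CCC[C@@H]1C[C@H]1[C@@H](C)/C=C/C=C(\C)CCC[C@@H](C)CC#C
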